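**Retrosynthetic overview**
1. Target 13 comes from its methyl ester 11 by a final, non-basic ester cleavage.
2. 11 comes from the 2-homogeranylchromone 8 by breaking the C2–CH3 bond: a Cu-catalysed enantioselective methyl addition to the aromatic 4-silyloxybenzopyrylium ion made from 8 in the flask. This dearomatisation sets the only stereocentre.
3. 8 comes from the 2-methylchromone 5 and geranyl bromide 6 by vinylogous alkylation; the (E)-alkene is bought with 6.
4. 5 comes from methyl 3-acetyl-4-hydroxybenzoate 3 and an amide acetal; 3 comes from methylparaben 1 by acetylation and Fries rearrangement.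
5. Ring order: the benzene ring is bought with 1; the γ-pyranone ring is closed in step 2 (the only ring built) and dearomatised in step 4.

Assumption: the facial sense of the new Cu/Ph-BPE methylation is not known in advance; the route is written for the Ph-BPE enantiomer that gives (2S)-11 (both are commercial).

**Step 1**
Reactants: 1 methyl 4-hydroxybenzoate
Product: 3 methyl 3-acetyl-4-hydroxybenzoate, via methyl 4-acetoxybenzoate 2 (not isolated)
Conditions: Ac2O (1.2 equiv), cat. H2SO4, 80 °C, volatiles removed; then AlCl3 (3 equiv), neat, 150 °C, 2 h; ice/HCl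
Reagents that add atoms: acetic anhydride, CC(=O)OC(C)=O
Why: O-acetylation followed by AlCl3-mediated Fries rearrangement; the para position is blocked by the ester, so the acyl group can only migrate to the ortho carbon (no stereocentre).

**Step 2**
Reactants: 3 methyl 3-acetyl-4-hydroxybenzoate
Product: 5 methyl 2-methyl-4-oxo-4H-chromene-6-carboxylate, via enaminone 4 (not isolated)
Conditions: MeC(OMe)2NMe2 (2 equiv), toluene, 110 °C, 4 h; then AcOH, 100 °C, 2 h
Reagents that add atoms: N,N-dimethylacetamide dimethyl acetal, CC(OC)(OC)N(C)C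
Why: the amide acetal condenses with the acetyl CH3 to a β-dimethylamino enone, and the phenol then closes the pyranone by addition–elimination with loss of Me2NH (enaminone chromone synthesis; no stereocentre).

**Step 3**
Reactants: 5 methyl 2-methyl-4-oxo-4H-chromene-6-carboxylate; 6 geranyl bromide [(2E)-1-bromo-3,7-dimethylocta-2,6-diene]
Product: 8 methyl 2-[(3E)-4,8-dimethylnona-3,7-dien-1-yl]-4-oxo-4H-chromene-6-carboxylate, via lithium dienolate 7 (not isolated)
Conditions: LDA (commercial solution, 1.1 equiv), THF, −78 °C, 5 added to the base; then 6 (1.2 equiv), DMPU, −78 → −30 °C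
Reagents that add atoms: lithium diisopropylamide, [Li+].CC(C)[N-]C(C)C (only the Li of 7; nothing in 8)
Why: vinylogous deprotonation of the 2-methyl group gives an extended dienolate that is alkylated at the exocyclic carbon (which restores the pyranone) by SN2 at the primary allylic bromide, so the (E)-alkene of 6 is carried over unchanged (vinylogous enolate alkylation).

**Step 4**
Reactants: 8 methyl 2-[(3E)-4,8-dimethylnona-3,7-dien-1-yl]-4-oxo-4H-chromene-6-carboxylate
Product: 11 methyl (2S)-2-[(3E)-4,8-dimethylnona-3,7-dien-1-yl]-2-methyl-4-oxo-3,4-dihydro-2H-chromene-6-carboxylate, via silyloxybenzopyrylium triflate 9 (not isolated), via silyl enol ether 10 (not isolated)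
Conditions: TMSOTf (2 equiv), CH2Cl2, 0 °C, 30 min; then CuBr·SMe2 (10 mol %), Ph-BPE (12 mol %, using the enantiomer that gives the 2S centre), MeMgBr (2 equiv, slow addition), −78 °C, 12 h; then 1 M HCl, THF, 0 °C
Reagents that add atoms: methylmagnesium bromide, C[Mg]Br (the C2 methyl); trimethylsilyl trifluoromethanesulfonate, C[Si](C)(C)OS(=O)(=O)C(F)(F)F (silyl group and triflate of 9 and 10 only, lost on work-up)
Why: Proposed new method: O-silylation turns the γ-pyranone of 8 into the aromatic, strongly electrophilic 4-silyloxybenzopyrylium 9 (the 6-ester raises its electrophilicity further); the chiral (Ph-BPE)Cu–CH3 species formed from MeMgBr π-binds C2=C3 on one face, and oxidative addition at C2 followed by reductive elimination forms the C2–CH3 bond, so the catalyst fixes the (2S) tetrasubstituted centre while the ring loses its aromaticity as silyl enol ether 10, which dilute acid hydrolyses to 11; the closest known reactions are Lewis-acid-assisted Cu/diphosphine-catalysed enantioselective Grignard additions to chromones and quinolones, Cu-catalysed dearomative Grignard additions to pyridinium ions, Cu-catalysed conjugate additions that build quaternary centres on β-substituted cyclic enones, and racemic nucleophile additions at C2 of 4-silyloxybenzopyrylium triflates.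

**Step 5**
Reactants: 11 methyl (2S)-2-[(3E)-4,8-dimethylnona-3,7-dien-1-yl]-2-methyl-4-oxo-3,4-dihydro-2H-chromene-6-carboxylate
Product: 13 (2S)-2-[(3E)-4,8-dimethylnona-3,7-dien-1-yl]-2-methyl-4-oxo-3,4-dihydro-2H-chromene-6-carboxylic acid, via trimethylstannyl ester 12 (not isolated)
Conditions: Me3SnOH (8 equiv), 1,2-dichloroethane, 80 °C; then 5 % aq. HCl wash
Reagents that add atoms: trimethyltin hydroxide, C[Sn](C)(C)O (one carboxyl O of 13; the SnMe3 group only in 12)
Why: tin hydroxide-mediated methyl ester cleavage (acyl–oxygen hydrolysis through the tin carboxylate) runs under near-neutral conditions, so no enolate is formed at C3 and the C2 centre is not exposed to retro-oxa-Michael ring opening; the stereocentre is untouched.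

**Compound list**
1 | methyl 4-hydroxybenzoate (methylparaben) | COC(=O)c1ccc(O)cc1 | starting material
2 | methyl 4-acetoxybenzoate | COC(=O)c1ccc(OC(C)=O)cc1 | intermediate (not isolated)
3 | methyl 3-acetyl-4-hydroxybenzoate | COC(=O)c1ccc(O)c(C(C)=O)c1 | intermediate
4 | methyl 3-[(2E)-3-(dimethylamino)but-2-enoyl]-4-hydroxybenzoate | COC(=O)c1ccc(O)c(c1)C(=O)/C=C(\C)N(C)C | intermediate (not isolated)
5 | methyl 2-methyl-4-oxo-4H-chromene-6-carboxylate | COC(=O)c1ccc2oc(C)cc(=O)c2c1 | intermediate
6 | geranyl bromide, (2E)-1-bromo-3,7-dimethylocta-2,6-diene | CC(C)=CCC/C(C)=C/CBr | starting material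
7 | lithium 6-(methoxycarbonyl)-2-methylidene-2H-chromen-4-olate | C=C1C=C([O-])c2cc(C(=O)OC)ccc2O1.[Li+] | intermediate (not isolated)
8 | methyl 2-[(3E)-4,8-dimethylnona-3,7-dien-1-yl]-4-oxo-4H-chromene-6-carboxylate | CC(C)=CCC/C(C)=C/CCc1cc(=O)c2cc(C(=O)OC)ccc2o1 | intermediate
9 | 2-[(3E)-4,8-dimethylnona-3,7-dien-1-yl]-6-(methoxycarbonyl)-4-[(trimethylsilyl)oxy]chromenylium trifluoromethanesulfonate | CC(C)=CCC/C(C)=C/CCc1cc(O[Si](C)(C)C)c2cc(C(=O)OC)ccc2[o+]1.[O-]S(=O)(=O)C(F)(F)F | intermediate (not isolated)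
10 | methyl (2S)-2-[(3E)-4,8-dimethylnona-3,7-dien-1-yl]-2-methyl-4-[(trimethylsilyl)oxy]-2H-chromene-6-carboxylate | CC(C)=CCC/C(C)=C/CC[C@@]1(C)C=C(O[Si](C)(C)C)c2cc(C(=O)OC)ccc2O1 | intermediate (not isolated)
11 | methyl (2S)-2-[(3E)-4,8-dimethylnona-3,7-dien-1-yl]-2-methyl-4-oxo-3,4-dihydro-2H-chromene-6-carboxylate | CC(C)=CCC/C(C)=C/CC[C@@]1(C)CC(=O)c2cc(C(=O)OC)ccc2O1 | intermediate
12 | trimethylstannyl (2S)-2-[(3E)-4,8-dimethylnona-3,7-dien-1-yl]-2-methyl-4-oxo-3,4-dihydro-2H-chromene-6-carboxylate | CC(C)=CCC/C(C)=C/CC[C@@]1(C)CC(=O)c2cc(C(=O)O[Sn](C)(C)C)ccc2O1 | intermediate (not isolated)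
13 | (2S)-2-[(3E)-4,8-dimethylnona-3,7-dien-1-yl]-2-methyl-4-oxo-3,4-dihydro-2H-chromene-6-carboxylic acid | CC(C)=CCC/C(C)=C/CC[C@@]1(C)CC(=O)c2cc(C(=O)O)ccc2O1 | target

**Totals**
Total step count: 5. Longest linear sequence: 5 steps (1 → 3 → 5 → 8 → 11 → 13); geranyl bromide 6 enters in step 3.

**Steps most likely to fail, with fallbacks**

Step 4 (enantioselective dearomative methylation). The 2-alkylbenzopyrylium 9 has an acidic side-chain CH2 and may simply be deprotonated by MeMgBr, which returns 8 on work-up. An uncatalysed racemic addition could also erode the ee, and the hindered C2 may react slowly. The fallback sets out from 3 and comes back at 11. Kabbe condensation of 3 with commercial (E)-geranylacetone (CC(=O)CC/C=C(\C)CCC=C(C)C; pyrrolidine, MeOH, reflux; aldol condensation then oxa-Michael closure) gives the racemic methyl 2-[(3E)-4,8-dimethylnona-3,7-dien-1-yl]-2-methyl-4-oxo-3,4-dihydro-2H-chromene-6-carboxylate F1. Preparative chiral SFC then gives 11 and the unwanted methyl (2R)-2-[(3E)-4,8-dimethylnona-3,7-dien-1-yl]-2-methyl-4-oxo-3,4-dihydro-2H-chromene-6-carboxylate F2, which can be re-racemised with DBU and recycled.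

Step 3 (vinylogous alkylation). The dienolate 7 can add to neutral chromone (self-condensation), attack the ester, or be alkylated twice. The fallback sets out from 3 and comes back at 8. Claisen condensation of 3 with methyl acetate (NaH, THF, reflux) gives methyl 4-hydroxy-3-(3-oxobutanoyl)benzoate F3. Its trianion (LDA, 3.3 equiv, THF, −78 → 0 °C) is alkylated at the terminal methyl carbon, its most basic site, with 6 to give methyl 3-[(6E)-7,11-dimethyl-3-oxododeca-6,10-dienoyl]-4-hydroxybenzoate F4. Cyclodehydration (cat. p-TsOH, MeOH, 50 °C) then closes the pyranone to 8.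

Step 5 (ester cleavage without racemisation). The deactivated aryl ester may react slowly, and any basic pathway risks retro-oxa-Michael racemisation at C2. The fallback sets out from 8 and comes back at 13, cleaving the ester before the stereocentre exists. LiOH (THF/H2O, rt; then HCl) converts 8 into 2-[(3E)-4,8-dimethylnona-3,7-dien-1-yl]-4-oxo-4H-chromene-6-carboxylic acid F5. Hexamethyldisilazane (CH2Cl2, reflux) gives trimethylsilyl 2-[(3E)-4,8-dimethylnona-3,7-dien-1-yl]-4-oxo-4H-chromene-6-carboxylate F6. Under the conditions of step 4, F6 gives 2-[(3E)-4,8-dimethylnona-3,7-dien-1-yl]-4-[(trimethylsilyl)oxy]-6-[(trimethylsilyl)oxycarbonyl]chromenylium trifluoromethanesulfonate F7 and then trimethylsilyl (2S)-2-[(3E)-4,8-dimethylnona-3,7-dien-1-yl]-2-methyl-4-[(trimethylsilyl)oxy]-2H-chromene-6-carboxylate F8. Dilute aqueous acid cleaves both silyl groups of F8 and gives 13 directly.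

**Further compounds**
F1 | step 4 | methyl (2RS)-2-[(3E)-4,8-dimethylnona-3,7-dien-1-yl]-2-methyl-4-oxo-3,4-dihydro-2H-chromene-6-carboxylate (racemate) | CC(C)=CCC/C(C)=C/CCC1(C)CC(=O)c2cc(C(=O)OC)ccc2O1
F2 | step 4 | methyl (2R)-2-[(3E)-4,8-dimethylnona-3,7-dien-1-yl]-2-methyl-4-oxo-3,4-dihydro-2H-chromene-6-carboxylate | CC(C)=CCC/C(C)=C/CC[C@]1(C)CC(=O)c2cc(C(=O)OC)ccc2O1
F3 | step 3 | methyl 4-hydroxy-3-(3-oxobutanoyl)benzoate | COC(=O)c1ccc(O)c(c1)C(=O)CC(C)=O
F4 | step 3 | methyl 3-[(6E)-7,11-dimethyl-3-oxododeca-6,10-dienoyl]-4-hydroxybenzoate | COC(=O)c1ccc(O)c(c1)C(=O)CC(=O)CC/C=C(\C)CCC=C(C)C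
F5 | step 5 | 2-[(3E)-4,8-dimethylnona-3,7-dien-1-yl]-4-oxo-4H-chromene-6-carboxylic acid | CC(C)=CCC/C(C)=C/CCc1cc(=O)c2cc(C(=O)O)ccc2o1
F6 | step 5 | trimethylsilyl 2-[(3E)-4,8-dimethylnona-3,7-dien-1-yl]-4-oxo-4H-chromene-6-carboxylate | CC(C)=CCC/C(C)=C/CCc1cc(=O)c2cc(C(=O)O[Si](C)(C)C)ccc2o1
F7 | step 5 | 2-[(3E)-4,8-dimethylnona-3,7-dien-1-yl]-4-[(trimethylsilyl)oxy]-6-[(trimethylsilyl)oxycarbonyl]chromenylium trifluoromethanesulfonate | CC(C)=CCC/C(C)=C/CCc1cc(O[Si](C)(C)C)c2cc(C(=O)O[Si](C)(C)C)ccc2[o+]1.[O-]S(=O)(=O)C(F)(F)F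
F8 | step 5 | trimethylsilyl (2S)-2-[(3E)-4,8-dimethylnona-3,7-dien-1-yl]-2-methyl-4-[(trimethylsilyl)oxy]-2H-chromene-6-carboxylate | CC(C)=CCC/C(C)=C/CC[C@@]1(C)C=C(O[Si](C)(C)C)c2cc(C(=O)O[Si](C)(C)C)ccc2O1
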